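The vessel is closed, stirred and isothermal, and at the start all of the solid substrate lies undissolved in it, so the solid is what I watch first.

| setting | ochre | green | flask |
|---|---|---|---|
| solid substrate | 0.80 M | 0.80 M | 0.80 M |
| reagent | 0.60 M | 0.90 M | 1.20 M |
| remark | run made earlier | run made earlier |  |
| time |  |  | 4.0 h |

| run | time / h | solid substrate / % | first product / % | other mono adduct / % |
|---|---|---|---|---|
| ochre | 0.333 | 97.4 | 0.8 | 0.4 |
| ochre | 0.667 | 93.4 | 0 | 0 |
| ochre | 1.00 | 93.2 | 0.2 | 1.2 |
| ochre | 2.00 | 86.5 | 1.4 | 1.3 |
| ochre | 4.00 | 72.2 | 3.6 | 6.9 |
| green | 0.333 | 99.3 | 0.8 | 0 |
| green | 0.667 | 94.0 | 1.0 | 0.1 |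
| green | 1.00 | 91.6 | 0.6 | 0.6 |
| green | 2.00 | 86.2 | 1.1 | 3.7 |
| green | 4.00 | 75.0 | 3.9 | 9.2 |

(scatter of a reading: 1 percentage point)

- given per volume of solution although it is solid: solid substrate
- what was read earlier has a scatter of 1 percentage point, one standard deviation
- on the list of suspects stand: starting material + reagent -> first product + by-product; starting material + reagent -> other mono adduct + by-product; reagent + first product -> bis adduct + by-product; reagent + other mono adduct -> bis adduct + by-product; solid substrate <-> starting material
- at the start none of the solid substrate is in solution

1. how much solid substrate there is at 4.0 h, in percent of the solid substrate charged (only what is still solid)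
2. how much first product there is at 4.0 h, in percent of the solid substrate charged
3. how much other mono adduct there is at 4.0 h, in percent of the solid substrate charged
4. how much bis adduct there is at 4.0 h, in percent of the solid substrate charged

I read the solid columns row against row. At 2.00 h the ochre run reads 86.5 % and the green run 86.2 %, inside the scatter of 1 percentage point. At 4.00 h they read 72.2 % and 75.0 %, and the green run, with 0.90 M of reagent against 0.60 M, reads the higher solid. That gap of 2.8 points lies between two scattered readings, so I can read no clear effect of reagent on the loss of solid from these two runs, and I take one pace for both.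

Down the ochre column the loss by 4.00 h is twice the loss by 2.00 h: a straight line, close to zero order. Solid and both mono adducts leave 17.3 % unread at 4.00 h in the ochre run and 11.9 % in the green run, a rest that is dissolved starting material and bis adduct.

The mean of both runs at 4.00 h gives 15.2 h. I call this the clearing time: the time the whole charge takes to leave at the pace read so far. For the flask, with 1.20 M of reagent on the same 0.80 M of solid, one division gives me 73.6 % of solid at 4.0 h.

The forecast says 74 % solid, 4.5 % first product, 10 % other mono adduct and 1 % bis adduct, holding that “dissolution looks rate-limiting and roughly zero-order”.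

The flask gives 73.3 % solid substrate, 4.22 % first product, 8.49 % other mono adduct and 3.96 % bis adduct.

    starting material + reagent → first product + by-product (k = 0.220 M⁻¹ h⁻¹)
    starting material + reagent → other mono adduct + by-product (k = 0.310 M⁻¹ h⁻¹)
    reagent + first product → bis adduct + by-product (k = 0.310 M⁻¹ h⁻¹)
    reagent + other mono adduct → bis adduct + by-product (k = 0.0800 M⁻¹ h⁻¹)
    solid substrate ⇌ starting material, rate k5*(cs5 - [starting material]) while solid is left; crystals form when [starting material] > cs5 (solubility = 0.390 M, k = 0.160 h⁻¹)

At 4.00 h the flask holds 10.0 % of starting material, which is made 1.13 times faster than it is used up, each step taken net. The clearing time of 15.2 h gives 73.6 % of solid against the 73.3 % found. Left until 10 h, the same flask should hold 34.2 % by the clearing time, and it holds 37.9 %.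

The readings come from a simulation for substances that don't exist; scatter was added.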